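The route rests on disconnecting the bond between quaternary carbon C1 of the cyclopentane (ring B) and the arene carbon (ring A) that lies ortho to the phenolic oxygen. Two features are exploited. This oxygen is the direct neighbour of the bonding arene carbon, and C3, which carries the bromomethylidene group, is 1,3-related to C1. The two C7 halves are therefore tied as an O–C3 allyl aryl ether and joined at carbon by an aromatic Claisen rearrangement. In one operation it forges the hindered aryl–C1 bond, sets the quaternary stereocentre by 1,3-chirality transfer, liberates the phenol and places a C2=C3 alkene for the endgame. The precursor is an enantioenriched 2,3-dimethylcyclopent-2-enyl aryl ether.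

Key step: step 3

Remark (locants and geometry): ring A is the arene. Ring B is the cyclopentane with C1 = quaternary carbon, C2 = CH(CH3), C3 = ring carbon of the exocyclic double bond, and C4 and C5 = CH2. The structure is read as (1R,2R,3Z), that is, C2–CH3 cis to the aryl group and the vinylic Br on the C2 side of the double bond.

Step 1
Reactants: 1 2,3-dimethylcyclopent-2-en-1-one
Product: 2 (1R)-2,3-dimethylcyclopent-2-en-1-ol
Conditions: (S)-Me-CBS oxazaborolidine (10 mol %), BH3·SMe2, THF, −20 °C; MeOH quench
Reagents that add atoms: none
Why: Corey–Bakshi–Shibata reduction, in which the catalyst–borane complex binds the carbonyl oxygen away from the larger, methyl-substituted alkenyl flank and delivers hydride to one face in a 1,2-manner, so the (S)-catalyst should give the (R)-allylic alcohol from which all later stereochemistry is relayed.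

Step 2
Reactants: 2 (1R)-2,3-dimethylcyclopent-2-en-1-ol; 3 4-bromo-3-methylphenol
Product: 4 1-bromo-4-{[(1S)-2,3-dimethylcyclopent-2-en-1-yl]oxy}-2-methylbenzene
Conditions: PPh3, DIAD, toluene, −20 to 0 °C
Reagents that add atoms: none
Why: Mitsunobu etherification, in which the phenoxide displaces the oxyphosphonium group at the secondary allylic carbon in an SN2 manner with inversion, while SN2' attack would have to occur at a fully substituted alkene carbon and is disfavoured.

Step 3
Reactants: 4 1-bromo-4-{[(1S)-2,3-dimethylcyclopent-2-en-1-yl]oxy}-2-methylbenzene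
Product: 6 4-bromo-2-[(1R)-1,2-dimethylcyclopent-2-en-1-yl]-5-methylphenol, via dienone 5 (not isolated)
Conditions: Eu(fod)3 (10 mol %), toluene, 60–80 °C
Reagents that add atoms: none
Why: Eu(fod)3 binds the ether oxygen, weakens the O–C3 bond and triggers a concerted suprafacial [3,3]-sigmatropic shift (aromatic Claisen rearrangement) in which the free ortho carbon of ring A bonds to the methyl-bearing alkene carbon C1 while the double bond moves to C2=C3, so that the whole C7 ring B fragment passes from oxygen to carbon, and dienone 5 then tautomerises to phenol 6. The closest known reaction type is the Eu(fod)3-catalysed Claisen rearrangement of enantioenriched cycloalkenyl aryl ethers with 1,3-chirality transfer, and the thermal rearrangement of prenyl aryl ethers shows that benzylic quaternary carbons can be made this way. No ring of the product is closed; the only cyclic array is the six-membered, boat-like pericyclic transition state imposed by the cyclopentene. The new quaternary stereocentre C1 is controlled by the C3–O stereocentre of 4, since the ring lets the arene reach C1 only on the face from which oxygen leaves, so (S)-4 should give (R)-6. Regioselectivity is needed between the two ortho positions and is secured by the ring A methyl group, which crowds its neighbouring ortho carbon, while the bromine blocks the para position against a follow-up Cope shift. The two alkene methyl groups stabilise the partial allyl cation character of the transition state and so offset the steric cost at C1, but they also favour ionisation, which is why a mild oxophilic Lewis acid in a non-polar solvent is chosen instead of strong Lewis acids or temperatures near 200 °C.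

Step 4
Reactants: 6 4-bromo-2-[(1R)-1,2-dimethylcyclopent-2-en-1-yl]-5-methylphenol
Product: 7 {4-bromo-2-[(1R)-1,2-dimethylcyclopent-2-en-1-yl]-5-methylphenoxy}(tert-butyl)dimethylsilane
Conditions: TBSOTf, 2,6-lutidine, CH2Cl2, −78 to 0 °C
Reagents that add atoms: tert-butyldimethylsilyl triflate (TBSOTf), CC(C)(C)[Si](C)(C)OS(=O)(=O)C(F)(F)F
Why: Silyl ether formation with the reactive triflate overcomes the hindrance of the ortho quaternary carbon, excess 2,6-lutidine keeps out acid that would add the phenol across C2=C3, and the silyl ether later prevents hemiketal formation with the C3 ketone and enlarges the aryl group for step 5.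

Step 5
Reactants: 7 {4-bromo-2-[(1R)-1,2-dimethylcyclopent-2-en-1-yl]-5-methylphenoxy}(tert-butyl)dimethylsilane
Product: 9 (1R,2R,3R)-3-[5-bromo-2-(tert-butyldimethylsilyloxy)-4-methylphenyl]-2,3-dimethylcyclopentan-1-ol, via alkylborane 8 (not isolated)
Conditions: BH3·THF, THF, 0 °C to rt; then NaBO3·4H2O, THF/H2O, rt
Reagents that add atoms: sodium perborate tetrahydrate (NaBO3·4H2O, oxygen atom of 9), [Na+].[Na+].O[B-]1(O)OO[B-](O)(O)OO1; borane–THF (boron of 8 only), B.C1CCOC1
Why: Hydroboration–oxidation, in which boron adds to the less substituted C3 and hydrogen to C2 in a syn manner from the ring face that carries the C1 methyl group, opposite the bulky silyloxyaryl group, so that the C2 methyl group is pushed cis to the aryl group and the mild perborate oxidation proceeds with retention without cleaving the aryl silyl ether.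

Step 6
Reactants: 9 (1R,2R,3R)-3-[5-bromo-2-(tert-butyldimethylsilyloxy)-4-methylphenyl]-2,3-dimethylcyclopentan-1-ol
Product: 10 (2R,3R)-3-[5-bromo-2-(tert-butyldimethylsilyloxy)-4-methylphenyl]-2,3-dimethylcyclopentan-1-one
Conditions: Dess–Martin periodinane, CH2Cl2, 0 °C to rt
Reagents that add atoms: none
Why: Dess–Martin oxidation works under nearly neutral conditions and does not enolise the ketone, so the kinetically set and thermodynamically less favoured C2 configuration (methyl cis to aryl) should be preserved.

Step 7
Reactants: 10 (2R,3R)-3-[5-bromo-2-(tert-butyldimethylsilyloxy)-4-methylphenyl]-2,3-dimethylcyclopentan-1-one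
Product: 11 {4-bromo-2-[(1R,2R)-3-(dibromomethylidene)-1,2-dimethylcyclopentyl]-5-methylphenoxy}(tert-butyl)dimethylsilane
Conditions: CBr4, PPh3, CH2Cl2, 0 °C (ylide preformed); then 10, 0 to 40 °C
Reagents that add atoms: carbon tetrabromide (CBr4), BrC(Br)(Br)Br
Why: Ramirez olefination (Wittig-type dibromomethylenation), in which the weakly basic ylide Ph3P=CBr2 adds to the strained cyclopentanone carbonyl from the face opposite the aryl group without deprotonating C2, so no geometry issue arises at this stage and the C2 stereocentre becomes non-epimerisable.

Step 8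
Reactants: 11 {4-bromo-2-[(1R,2R)-3-(dibromomethylidene)-1,2-dimethylcyclopentyl]-5-methylphenoxy}(tert-butyl)dimethylsilane
Product: 12 {4-bromo-2-[(1R,2R,3Z)-3-(bromomethylidene)-1,2-dimethylcyclopentyl]-5-methylphenoxy}(tert-butyl)dimethylsilane
Conditions: Pd(PPh3)4 (5 mol %), Bu3SnH (1.05 equiv), toluene, rt
Reagents that add atoms: none
Why: Palladium-catalysed stereoselective hydrogenolysis of a 1,1-dibromoalkene with Bu3SnH, in which zerovalent palladium should insert faster into the vinylic C–Br bond on the open C4H2 side than into the one shielded by the C2 methine and quaternary C1, and faster than into the electron-rich aryl bromide at room temperature, so that hydride transfer with retention leaves the bromine on the C2 side (Z).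

Step 9
Reactants: 12 {4-bromo-2-[(1R,2R,3Z)-3-(bromomethylidene)-1,2-dimethylcyclopentyl]-5-methylphenoxy}(tert-butyl)dimethylsilane
Product: 13 4-bromo-2-[(1R,2R,3Z)-3-(bromomethylidene)-1,2-dimethylcyclopentyl]-5-methylphenol
Conditions: TBAF, AcOH, THF, 0 °C
Reagents that add atoms: none
Why: Fluoride-induced cleavage of the aryl silyl ether, buffered with acetic acid, is fast at 0 °C and avoids both strong acid, which could add the phenol to the exocyclic alkene, and strong base, so both C–Br bonds, the alkene geometry and the stereocentres stay untouched.

Compound list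
1 | 2,3-dimethylcyclopent-2-en-1-one | CC1=C(C)C(=O)CC1 | starting material
2 | (1R)-2,3-dimethylcyclopent-2-en-1-ol | O[C@@H]1CCC(C)=C1C | intermediate
3 | 4-bromo-3-methylphenol | Cc1cc(O)ccc1Br | starting material
4 | 1-bromo-4-{[(1S)-2,3-dimethylcyclopent-2-en-1-yl]oxy}-2-methylbenzene | Cc1cc(O[C@H]2CCC(C)=C2C)ccc1Br | intermediate
5 | 4-bromo-6-[(1S)-1,2-dimethylcyclopent-2-en-1-yl]-3-methylcyclohexa-2,4-dien-1-one (dienone, not isolated; same spatial arrangement at C1 as in 6, the descriptor differs only through CIP priorities; the ring CH centre is left open because it is lost on tautomerisation) | O=C1C=C(C)C(Br)=CC1[C@]2(C)CCC=C2C | intermediate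
6 | 4-bromo-2-[(1R)-1,2-dimethylcyclopent-2-en-1-yl]-5-methylphenol | Cc1cc(O)c([C@]2(C)CCC=C2C)cc1Br | intermediate
7 | {4-bromo-2-[(1R)-1,2-dimethylcyclopent-2-en-1-yl]-5-methylphenoxy}(tert-butyl)dimethylsilane | Cc1cc(O[Si](C)(C)C(C)(C)C)c([C@]2(C)CCC=C2C)cc1Br | intermediate
8 | alkylborane (not isolated): BH2 on C3 on the face of the C1 methyl group, cis to C2–H, trans to the C2 methyl group and to the aryl group | Cc1cc(O[Si](C)(C)C(C)(C)C)c([C@]2(C)CC[C@@H](B)[C@@H]2C)cc1Br | intermediate
9 | (1R,2R,3R)-3-[5-bromo-2-(tert-butyldimethylsilyloxy)-4-methylphenyl]-2,3-dimethylcyclopentan-1-ol | Cc1cc(O[Si](C)(C)C(C)(C)C)c([C@]2(C)CC[C@@H](O)[C@@H]2C)cc1Br | intermediate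
10 | (2R,3R)-3-[5-bromo-2-(tert-butyldimethylsilyloxy)-4-methylphenyl]-2,3-dimethylcyclopentan-1-one | Cc1cc(O[Si](C)(C)C(C)(C)C)c([C@]2(C)CCC(=O)[C@@H]2C)cc1Br | intermediate
11 | {4-bromo-2-[(1R,2R)-3-(dibromomethylidene)-1,2-dimethylcyclopentyl]-5-methylphenoxy}(tert-butyl)dimethylsilane | Cc1cc(O[Si](C)(C)C(C)(C)C)c([C@]2(C)CCC(=C(Br)Br)[C@@H]2C)cc1Br | intermediate
12 | {4-bromo-2-[(1R,2R,3Z)-3-(bromomethylidene)-1,2-dimethylcyclopentyl]-5-methylphenoxy}(tert-butyl)dimethylsilane | Cc1cc(O[Si](C)(C)C(C)(C)C)c([C@]2(C)CC/C(=C/Br)[C@@H]2C)cc1Br | intermediate
13 | 4-bromo-2-[(1R,2R,3Z)-3-(bromomethylidene)-1,2-dimethylcyclopentyl]-5-methylphenol | Cc1cc(O)c([C@]2(C)CC/C(=C/Br)[C@@H]2C)cc1Br | target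

Total step count: 9
Longest linear sequence: 9 steps (1 to 13)

Steps most likely to fail

1. Step 3.
- What may go wrong: heterolysis of the activated O–C3 bond may outrun the concerted shift. This would erode the chirality transfer or lead to elimination of the phenol instead of C–C bond formation at the crowded alkene carbon.
- Fallback: an intermolecular copper-mediated anti-SN2' arylation that sets out from alcohol 2 and phenol 3 and comes back to the route at silyl ether 7.
- Ring B partner: alcohol 2 is esterified with picolinic acid (EDC·HCl, DMAP, CH2Cl2) to (1R)-2,3-dimethylcyclopent-2-en-1-yl pyridine-2-carboxylate F1.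
- Ring A partner: phenol 3 is iodinated at the open ortho position para to the methyl group (NIS, cat. TsOH, MeCN) to 4-bromo-2-iodo-5-methylphenol F2. This is silylated (TBSCl, imidazole, DMF) to (4-bromo-2-iodo-5-methylphenoxy)(tert-butyl)dimethylsilane F3.
- Coupling: selective iodine–magnesium exchange (iPrMgCl·LiCl, THF, −20 °C) gives [5-bromo-2-(tert-butyldimethylsilyloxy)-4-methylphenyl]magnesium chloride F4. After transmetalation with CuBr·SMe2, F4 should displace the chelating picolinate of F1 at the remote alkene carbon C1 from the face opposite the leaving group. This gives 7 with the same (R) configuration.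

2. Step 8.
- What may go wrong: the catalyst may discriminate too little between the two vinylic C–Br bonds, or reduction may run on to the methylidene compound.
- Fallback: a change from selective removal of one bromine to stereospecific introduction of a single bromine, setting out from ketone 10 and coming back at 12.
- Olefination: ketone 10 is olefinated with lithiated bis(pinacolato)borylmethane (CH2(Bpin)2, LiTMP, THF, −78 °C to rt, boron–Wittig reaction). This should place boron on the open C4 side and give the (E)-alkenylboronate F5.
- Bromination with inversion: Br2 (CH2Cl2, −78 °C) adds in an anti manner to give the vicinal dibromide F6. NaOMe/MeOH then induces anti elimination of boron and the tertiary bromide, which inverts the geometry and places the bromine on the C2 side as in 12.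

3. Step 2.
- What may go wrong: ionisation of the electron-rich allylic oxyphosphonium intermediate would cause partial racemisation, and elimination to the diene may compete with substitution.
- Fallback: the ether is made by forming the aryl–oxygen bond instead of the alkyl–oxygen bond, setting out from enone 1 and coming back at ether 4.
- Alcohol: enone 1 is reduced with the enantiomeric catalyst ((R)-Me-CBS oxazaborolidine, BH3·SMe2, THF) to (1S)-2,3-dimethylcyclopent-2-en-1-ol F7.
- O-Arylation: the sodium alkoxide of F7 (NaH, toluene, 0 °C) is O-arylated without a metal catalyst by (4-bromo-3-methylphenyl)(2,4,6-trimethoxyphenyl)iodonium tosylate F8. F8 is made from commercial 1-bromo-4-iodo-2-methylbenzene, mCPBA, TsOH·H2O and 1,3,5-trimethoxybenzene.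
- Stereochemical outcome: ligand coupling at hypervalent iodine transfers the less electron-rich aryl group. The C–O bond at the stereocentre is never broken, so the configuration is retained and 4 results.

Further compounds
F1 | step 3 | (1R)-2,3-dimethylcyclopent-2-en-1-yl pyridine-2-carboxylate | O=C(O[C@@H]1CCC(C)=C1C)c1ccccn1
F2 | step 3 | 4-bromo-2-iodo-5-methylphenol | Cc1cc(O)c(I)cc1Br
F3 | step 3 | (4-bromo-2-iodo-5-methylphenoxy)(tert-butyl)dimethylsilane | Cc1cc(O[Si](C)(C)C(C)(C)C)c(I)cc1Br
F4 | step 3 | [5-bromo-2-(tert-butyldimethylsilyloxy)-4-methylphenyl]magnesium chloride | Cc1cc(O[Si](C)(C)C(C)(C)C)c([Mg]Cl)cc1Br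
F5 | step 8 | (E)-alkenylboronate: pinacol boronate of 12 with Bpin in place of Br but on the C4 side of the double bond | Cc1cc(O[Si](C)(C)C(C)(C)C)c([C@]2(C)CC/C(=C\B3OC(C)(C)C(C)(C)O3)[C@@H]2C)cc1Br
F6 | step 8 | vicinal dibromide from anti addition of Br2 to F5 (tertiary Br on C3, exocyclic CHBr–Bpin; drawn for bromonium formation on the face opposite the aryl group) | Cc1cc(O[Si](C)(C)C(C)(C)C)c([C@]2(C)CC[C@@](Br)([C@H](Br)B3OC(C)(C)C(C)(C)O3)[C@@H]2C)cc1Br
F7 | step 2 | (1S)-2,3-dimethylcyclopent-2-en-1-ol | O[C@H]1CCC(C)=C1C
F8 | step 2 | (4-bromo-3-methylphenyl)(2,4,6-trimethoxyphenyl)iodonium 4-methylbenzenesulfonate | Cc1cc([I+]c2c(OC)cc(OC)cc2OC)ccc1Br.Cc1ccc(cc1)S(=O)(=O)[O-]
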